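## Structural features

The target is a resveratrol tetramer with ten free phenolic hydroxyl groups, in which an E-stilbene C=C joins a flat benzofuran half to a tetracyclic half with four stereocentres. In the left half the benzofuran (ring B fused to the furan) carries ring A (4-hydroxyphenyl) on C2, ring C (3,5-dihydroxyphenyl) on C3, a hydroxyl on C6 and the stilbene carbon on C4, so C3 and C4 are peri and crowded. In the right half ring D (a hydroxyphenyl ring, C-linked ortho to its OH and para to the stilbene) sits on Ca of a seven-membered carbocycle made of Ca, Cd, two carbons of ring F, Cb and two carbons of ring E; ring E is also fused to a 2,3-dihydrofuran through its oxygen, Cc and Cb, and rings G and H (4-hydroxyphenyl) sit on Cd and Cc. The stereocentres form two adjacent pairs, Cc(S)–Cb(S) with rings H and F trans on the dihydrofuran and Ca(R)–Cd(S) with rings D and G trans on the seven-membered ring; the pairs are linked through ring E, where H–Ca and H–Cb lie on the same face. Fragile elements are the electron-rich stilbene (protonation, E/Z isomerisation, cyclisation onto ring C), the benzylic O–Cc bond (ionised by acid), any cation at Cd next to H–Ca, and the polyphenol itself (oxidation), so the phenols stay methylated until the last step. The real difficulty is the absolute and relative control of Ca, Cd, Cb and Cc on a ring system with few handles, together with the crowded 2,3-diaryl-4-substituted benzofuran. The key step uses the fact that C2 and C3 of the furan both carry aryl groups: ring C with C3 can enter as a ketone placed ortho to the C4 side chain, ring A with C2 as an ester on the C7a oxygen, and the C2=C3 bond is then made last, so nothing has to be coupled beside C4.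

## Logic of the disconnections

30 to 29. The ten O–CH3 bonds are cut, so that every phenol oxygen is methylated in 29. The free polyphenol is oxidised easily and would quench bases, Lewis acids and organometallic reagents; one ether type needs one final step. The gain is that all C–C bond formation runs on inert aryl methyl ethers. The demand is a final ether cleavage that neither ionises the O–Cc bond nor protonates the stilbene.

29 to 10 and 28. The stilbene C=C is cut. It is the only link between the halves and can be formed with E geometry under basic conditions by a phosphonate olefination. The gain is that the stereocentre-free benzofuran and the tetracycle are made independently; phosphorus goes on the benzofuran side, where the benzylic carbon exists from the start, and the formyl group on ring D, where it is unhindered. The forward step must be E-selective and must tolerate a carbanion flanked by ring C.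

10 to 9 to 8. The C–P bond, then the O–Si bond, are cut. The benzylic oxygen has to be masked through the Lewis-acid and titanium steps and is exchanged for phosphorus only afterwards. The gain is a spectator group that offers the titanium reagent no carbonyl. The demand is a C–O to C–P exchange without a persistent benzylic halide on an electron-rich ring.

8 to 7. The C2=C3 bond of the furan is cut and both carbons get their oxygen back, C3 as a diaryl ketone and C2 as the carbonyl of an aryl ester on O1. Cutting here makes the crowded 2,3-diaryl pattern the result of two acylations. The heterocycle disappears. The forward step must reduce two carbonyl groups to one C=C intramolecularly and leave ethers alone.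

7 to 5 and 6, 5 to 4. The ester C–O bond is cut, then the phenol is traced to its methyl ether (O–CH3). 6 carries ring A and C2 as one commercial piece, and the methyl ether is what the preceding acylation needs. The demand is a demethylation that singles out the methoxy group beside the ketone and spares the silyl ether.

4 to 2 and 3, 2 to 1. The aryl–C(=O) bond is cut, then the O–Si bond. 3 carries ring C and C3; 1 carries the C4 carbon and both oxygens of ring B in the right places. The gain is two commercial building blocks. The demand is acylation ortho to the side chain and not between the two methoxy groups.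

28 to 27. The ring D–CHO bond is cut back to a C–Br bond. A bromine atom survives every earlier step, a formyl group would not. The gain is one robust handle carried from the first core step. The demand is halogen–metal exchange in the presence of benzylic C–H bonds and the dihydrofuran.

27 to 25 (through 26), 25 to 23 and 24. The O–Cc bond is cut, which leaves a Cb=Cc alkene (26) and, one stage back, a tertiary alcohol at Cb (25). Then the Cb–Cc bond is cut to a ketone at Cb (23) and a benzylic Grignard reagent (24). Cc arrives with ring H as one unit, and the ring closure is reversible, so both centres can settle thermodynamically. The gain is that the dihydrofuran and two stereocentres reduce to a ketone. The demand is a trans ring and the Cb configuration with H–Cb and H–Ca on the same face.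

23 to 22 to 21. The O–CH3 bond of ring E beside the ketone and the O–CH3 bond of ring D are cut in turn. The ring E oxygen must be free to become the furan oxygen, and the ring D oxygen must be protected. The gain is that the ketone itself marks the methoxy group to be removed. The demand is selective demethylation.

21 to 20. The Cd–ring F bond of the seven-membered ring is cut and Cd is joined to the oxygen of ring D, giving a 2,3-dihydrobenzofuran. That ring stores the benzylic cation at Cd and holds Ca as a configurationally stable centre. The seven-membered ring disappears. The forward ring closure onto ring F must beat proton loss at Ca and place ring G trans to ring D.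

20 to 19 and 3. The ring E–C(=O) bond is cut. Ring F and Cb come in one acylation, with the same acid chloride as in the other half. The gain is one step for a ring and the Cb carbon. The demand is acylation ortho to the benzylic carbon without ionising the benzylic ether.

19 to 17 (through 18), 17 to 16. The Ca–Cd bond is cut as a carbene at Ca inserting into a C–H bond of an O–CH2–aryl group; the carbene goes back to a diazo group (18), a hydrazone (17) and a ketone (16). This is where absolute configuration enters, through a chiral catalyst. The gain is that the first stereocentre comes from an achiral diaryl ketone. The demand is high enantioselectivity and a ketone with only one ortho substituent.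

16 to 13 and 14 (through 15), 13 to 11 and 12. The aryl–C(=O) bond is cut to a nitrile and an aryl Grignard reagent, then the O–CH2 bond of the benzyl ether. All four pieces are commercial. The gain is a two-step entry to the diaryl ketone. The demand is mono-addition to the nitrile in the presence of an aryl bromide.

## Other disconnections considered

Alternative 1: The cut removes rings G and H. The Cd–ring G and Cc–ring H bonds are broken, both rings go back to anisole A3, and what remains is the aryl-free tetracycle A2 with a benzylic alcohol at Cd and a lactol at Cc. Forward, a boron Lewis acid would ionise both C–O bonds of A2 and the para carbon of A3 would capture each cation, which should give A1 without closing a ring.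
- In its favour: both 4-oxyphenyl rings come from the simplest arene in one operation. At both centres the aryl group arrives last and anti to the aryl group on the neighbouring carbon, which is the dependable way to a trans diaryl pair.
- Against it here: A2 must first be built with Ca and Cb already correct. Two cations are formed in one flask, the one at Cd sits beside H–Ca (elimination, aryl shift), and ortho attack of A3 competes. The chloride on ring D is harder to turn into the aldehyde than the bromide of 27.
- Comparison: for bringing in rings G and H the alternative is the better on step count (one step against steps 8, 16 and 17, where each ring arrives with its benzylic carbon). On the stereochemical argument at Cd it is the equal of step 13 (same cation, same anti attack, intermolecular instead of intramolecular). The chosen plan is stronger in that Ca is set by a catalyst. The alternative does not address the benzofuran and would be combined with step 5, not replace it.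

Alternative 2: The cut removes ring E. The Ca–ring E and Cb–ring E bonds are broken, ring E goes back to the aryne precursor A6 and the seven-membered ketone contracts to the indanone A5. Forward, fluoride would release the aryne from A6, the enolate carbon Ca of A5 would add to the aryne carbon remote from the methoxy group, the aryl anion would add to the ketone, and the strained four-membered alkoxide would fragment. Two C–C bonds form, the ring grows by two atoms, and the product should be A4.
- In its favour: A4 is the same compound as 22, so this competes directly with steps 8–14. The regiochemistry of a 3-methoxyaryne is predictable, and the trans indanone rests on well-known chemistry and a thermodynamic preference.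
- Against it here: aryne insertion into C–C bonds is best established for doubly activated carbons, and a simple α-aryl ketone enolate may stop at C- or O-arylation. More seriously, the fragmentation leaves a carbanion at Ca, so Ca is re-protonated in the seven-membered ring, and delivery of the proton anti to ring G would not obviously give the trans series.
- Comparison: on step count to 22 the alternative is probably the better. Structurally it is the equal (identical intermediate). Mechanistically it is anionic where steps 12 and 13 are cationic. The chosen plan has the advantage that Ca is made once under catalyst control and never becomes planar again, whereas the alternative needs an enantioselective route to A5.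

Alternative 3: The cut dismantles the benzene ring of the benzofuran (C7–C7a, C6–C7, C4–C5, C3a–C4), going back to the diaryl furyl diazomethyl ketone A8 and ethoxyacetylene A9. Forward, light would induce a Wolff rearrangement of A8 to the furylketene A10, which adds A9 in a [2+2] step. Four-electron ring opening, six-electron closure onto the furan and tautomerisation should then give the benzofuran-4-ol A7 (Danheiser benzannulation).
- In its favour: the oxygen pattern is set without ambiguity (free OH on C4, ethyl ether on C6). No Friedel–Crafts regiochemistry question and no BCl3 step arise, and the C4–OH can become a triflate for a palladium-catalysed coupling.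
- Against it here: the C4 oxygen must then be exchanged for carbon by a coupling right beside ring C, which is the peri coupling the chosen plan avoids by carrying the C4 carbon from 1. A8 needs a 2,3-diaryl furan with a diazoacetyl group, several steps and the photolysis of a diazo compound.
- Comparison: structurally the alternative builds the carbocycle on a furan, the chosen plan the furan on a benzene. Mechanistically it is a pericyclic cascade against a reductive carbonyl coupling; both are free of stereochemical questions and equal in that respect. 7 is four steps from 1, and A8 would hardly be shorter. After the key step the alternative could be the better by one step if the triflate of A7 were joined by a Heck reaction to a styrene made from 28 (two steps against steps 6, 7 and 19).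

Key step: step 5

Remarks on the chemistry:
- 14 and 24 are bought as THF solutions.
- Rh2(R-PTAD)4 is dirhodium tetrakis[(R)-(1-adamantyl)(phthalimido)acetate]. It is assumed to give the (2S,3R) series in step 11; if the sense of induction is the opposite, the mirror-image catalyst is used and nothing else changes.
- 7 and 8 were compared atom by atom with the target (ring A on C2, ring C on C3, carbon on C4, oxygen on C6) and need no correction. The triisopropylsilyl ether is kept as spectator group because it withstands SnCl4 and BCl3 at low temperature and offers the titanium reagent no carbonyl group.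

## Route

Step 1
Reactants: 1 3,5-dimethoxybenzyl alcohol
Product: 2 [(3,5-dimethoxybenzyl)oxy]triisopropylsilane
Conditions: i-Pr3SiCl, imidazole, DMF, rt
Reagents that add atoms: triisopropylsilyl chloride, CC(C)[Si](Cl)(C(C)C)C(C)C
Why: Standard silylation of a primary benzylic alcohol; the bulky silyl ether should survive the Lewis acids of steps 2 and 3 and is inert to the titanium reagent of step 5.

Step 2
Reactants: 2 [(3,5-dimethoxybenzyl)oxy]triisopropylsilane; 3 3,5-dimethoxybenzoyl chloride
Product: 4 (3,5-dimethoxyphenyl)[2,4-dimethoxy-6-(triisopropylsilyloxymethyl)phenyl]methanone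
Conditions: SnCl4, CH2Cl2, −20 → 0 °C
Reagents that add atoms: none
Why: Friedel–Crafts acylation at the position ortho to the side chain and para to a methoxy group; the site between the two methoxy groups is only ortho-activated and flanked twice, so the ketone should end up next to the future C4 carbon.

Step 3
Reactants: 4 (3,5-dimethoxyphenyl)[2,4-dimethoxy-6-(triisopropylsilyloxymethyl)phenyl]methanone
Product: 5 (3,5-dimethoxyphenyl)[2-hydroxy-4-methoxy-6-(triisopropylsilyloxymethyl)phenyl]methanone
Conditions: BCl3, CH2Cl2, −78 → −20 °C; then H2O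
Reagents that add atoms: none
Why: Chelation-controlled demethylation: boron binds the ketone and the ortho methoxy oxygen, and chloride removes only that methyl group; low temperature protects the silyl ether and the other methyl ethers.

Step 4
Reactants: 5 (3,5-dimethoxyphenyl)[2-hydroxy-4-methoxy-6-(triisopropylsilyloxymethyl)phenyl]methanone; 6 4-methoxybenzoyl chloride
Product: 7 2-(3,5-dimethoxybenzoyl)-5-methoxy-3-(triisopropylsilyloxymethyl)phenyl 4-methoxybenzoate
Conditions: Et3N, DMAP (cat.), CH2Cl2, 0 °C → rt
Reagents that add atoms: none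
Why: DMAP-catalysed O-acylation of the hydrogen-bonded phenol; it brings in ring A together with the carbon that becomes C2.

Step 5
Reactants: 7 2-(3,5-dimethoxybenzoyl)-5-methoxy-3-(triisopropylsilyloxymethyl)phenyl 4-methoxybenzoate
Product: 8 3-(3,5-dimethoxyphenyl)-6-methoxy-2-(4-methoxyphenyl)-4-(triisopropylsilyloxymethyl)benzofuran
Conditions: TiCl3, Zn, DME, reflux; 7 added over several hours to the excess reagent
Reagents that add atoms: none
Why: Low-valent titanium made from TiCl3 and Zn transfers electrons to the diaryl ketone and gives a titanium-bound ketyl or carbanion at the future C3. This carbon attacks the carbonyl carbon of the neighbouring aryl ester in a 5-exo-trig closure, so that O1, C7a, C3a, C3 and C2 form the new ring. The titanium-bound dioxygenated intermediate is then deoxygenated, driven by strong Ti–O bonds and by the aromatic furan, which leaves the C2=C3 bond. The closest known reaction type is the McMurry-type intramolecular ketone–ester coupling that converts ortho-acyloxy aryl ketones into 2,3-disubstituted benzofurans. No stereocentre is formed. The step needs chemoselectivity for the intramolecular ketone–ester coupling over pinacol-type dimerisation and over plain reduction of the ketone; the ortho ester, the two ortho substituents that shield the ketone from a second molecule, and slow addition to excess reagent should secure it. Methyl ethers and the silyl ether do not react, and since both aryl groups came in by acylation no cross-coupling is needed beside the CH2 group on C4.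

Step 6
Reactants: 8 3-(3,5-dimethoxyphenyl)-6-methoxy-2-(4-methoxyphenyl)-4-(triisopropylsilyloxymethyl)benzofuran
Product: 9 [3-(3,5-dimethoxyphenyl)-6-methoxy-2-(4-methoxyphenyl)benzofuran-4-yl]methanol
Conditions: n-Bu4NF, THF, 0 °C → rt
Reagents that add atoms: none
Why: Fluoride-induced desilylation frees the benzylic alcohol and leaves the methyl ethers alone.

Step 7
Reactants: 9 [3-(3,5-dimethoxyphenyl)-6-methoxy-2-(4-methoxyphenyl)benzofuran-4-yl]methanol
Product: 10 diethyl {[3-(3,5-dimethoxyphenyl)-6-methoxy-2-(4-methoxyphenyl)benzofuran-4-yl]methyl}phosphonate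
Conditions: P(OEt)3, ZnI2, toluene, 110 °C
Reagents that add atoms: triethyl phosphite, CCOP(OCC)OCC
Why: ZnI2-mediated Michaelis–Arbuzov-type conversion of an electron-rich benzylic alcohol: the zinc-activated C–O bond is replaced by C–P and one ethyl group leaves as ethanol, so no labile benzylic halide has to be handled.

Step 8
Reactants: 11 5-bromo-2-hydroxybenzonitrile; 12 4-methoxybenzyl chloride
Product: 13 5-bromo-2-[(4-methoxybenzyl)oxy]benzonitrile
Conditions: K2CO3, n-Bu4NI (cat.), DMF, 60 °C
Reagents that add atoms: none
Why: Williamson ether synthesis; the benzyl group delivers the future Cd with ring G, and its CH2 is the C–H bond used in step 11.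

Step 9
Reactants: 13 5-bromo-2-[(4-methoxybenzyl)oxy]benzonitrile; 14 3,5-dimethoxyphenylmagnesium chloride
Product: 16 {5-bromo-2-[(4-methoxybenzyl)oxy]phenyl}(3,5-dimethoxyphenyl)methanone, via N-magnesio ketimine 15 (not isolated)
Conditions: THF, 0 → 60 °C; then 2 M HCl, rt
Reagents that add atoms: water, O
Why: Grignard addition to the nitrile stops at the metallated ketimine, which cannot take up a second equivalent; mild acid hydrolysis gives the diaryl ketone, and the aryl bromide does not exchange with an aryl Grignard reagent.

Step 10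
Reactants: 16 {5-bromo-2-[(4-methoxybenzyl)oxy]phenyl}(3,5-dimethoxyphenyl)methanone
Product: 17 [{5-bromo-2-[(4-methoxybenzyl)oxy]phenyl}(3,5-dimethoxyphenyl)methylidene]hydrazine
Conditions: N2H4·H2O, AcOH (cat.), EtOH, 80 °C
Reagents that add atoms: hydrazine, NN
Why: Condensation of a ketone with one ortho substituent with hydrazine gives the N-unsubstituted hydrazone, the precursor of the diazo compound.

Step 11
Reactants: 17 [{5-bromo-2-[(4-methoxybenzyl)oxy]phenyl}(3,5-dimethoxyphenyl)methylidene]hydrazine
Product: 19 (2S,3R)-5-bromo-3-(3,5-dimethoxyphenyl)-2-(4-methoxyphenyl)-2,3-dihydrobenzofuran, via diaryldiazomethane 18 (not isolated)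
Conditions: MnO2, CH2Cl2, 0 °C; filtration; Rh2(R-PTAD)4 (1 mol %), CH2Cl2, 0 °C → rt
Reagents that add atoms: none
Why: MnO2 dehydrogenates the hydrazone to the diaryldiazomethane, and the chiral dirhodium tetracarboxylate turns it into a donor/donor carbene that inserts into a C–H bond of the ether CH2 (1,5 C–H insertion) to give the 2,3-cis-dihydrobenzofuran. The catalyst selects the carbene face and one of the two enantiotopic hydrogens; this fixes Ca (C3, R) for the rest of the synthesis, while the centre at C2 is provisional.

Step 12
Reactants: 19 (2S,3R)-5-bromo-3-(3,5-dimethoxyphenyl)-2-(4-methoxyphenyl)-2,3-dihydrobenzofuran; 3 3,5-dimethoxybenzoyl chloride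
Product: 20 {2-[(2S,3R)-5-bromo-2-(4-methoxyphenyl)-2,3-dihydrobenzofuran-3-yl]-4,6-dimethoxyphenyl}(3,5-dimethoxyphenyl)methanone
Conditions: SnCl4, CH2Cl2, −40 → −20 °C
Reagents that add atoms: none
Why: Friedel–Crafts acylation of ring E ortho to the benzylic carbon and para to a methoxy group (the two such positions are equivalent); ring D is deactivated by bromine and ring G is less electron-rich. The low temperature is meant to keep the benzylic ether from ionising.

Step 13
Reactants: 20 {2-[(2S,3R)-5-bromo-2-(4-methoxyphenyl)-2,3-dihydrobenzofuran-3-yl]-4,6-dimethoxyphenyl}(3,5-dimethoxyphenyl)methanone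
Product: 21 (10R,11S)-10-(5-bromo-2-hydroxyphenyl)-1,3,6,8-tetramethoxy-11-(4-methoxyphenyl)-10,11-dihydro-5H-dibenzo[a,d][7]annulen-5-one
Conditions: TfOH (0.2 equiv), (CF3)2CHOH/CH2Cl2, −20 → 0 °C
Reagents that add atoms: none
Why: The acid ionises the 4-methoxybenzylic C–O bond, and the cation at Cd is captured by the ortho carbon of ring F in an intramolecular Friedel–Crafts alkylation that closes the seven-membered ring and frees the ring D phenol. Allylic strain holds H–Ca in the plane of the cation, so ring E (with ring F) and ring D occupy opposite faces and the new bond forms anti to ring D (rings D and G trans, Cd S). The in-plane C–H bond is poorly aligned for proton loss, which should protect Ca.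

Step 14
Reactants: 21 (10R,11S)-10-(5-bromo-2-hydroxyphenyl)-1,3,6,8-tetramethoxy-11-(4-methoxyphenyl)-10,11-dihydro-5H-dibenzo[a,d][7]annulen-5-one
Product: 22 (10R,11S)-10-(5-bromo-2-methoxyphenyl)-1,3,6,8-tetramethoxy-11-(4-methoxyphenyl)-10,11-dihydro-5H-dibenzo[a,d][7]annulen-5-one
Conditions: MeI, K2CO3, acetone, 56 °C
Reagents that add atoms: iodomethane, CI
Why: Williamson methylation of the only free phenol protects ring D for the organometallic steps.

Step 15
Reactants: 22 (10R,11S)-10-(5-bromo-2-methoxyphenyl)-1,3,6,8-tetramethoxy-11-(4-methoxyphenyl)-10,11-dihydro-5H-dibenzo[a,d][7]annulen-5-one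
Product: 23 (10R,11S)-10-(5-bromo-2-methoxyphenyl)-6-hydroxy-1,3,8-trimethoxy-11-(4-methoxyphenyl)-10,11-dihydro-5H-dibenzo[a,d][7]annulen-5-one
Conditions: BCl3, CH2Cl2, −78 → 0 °C; then H2O
Reagents that add atoms: none
Why: Chelation-controlled demethylation: only the ring E methoxy group ortho to the ketone is cleaved. No acid-labile benzylic ether is present at this stage.

Step 16
Reactants: 23 (10R,11S)-10-(5-bromo-2-methoxyphenyl)-6-hydroxy-1,3,8-trimethoxy-11-(4-methoxyphenyl)-10,11-dihydro-5H-dibenzo[a,d][7]annulen-5-one; 24 4-methoxybenzylmagnesium chloride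
Product: 25 (10R,11S)-10-(5-bromo-2-methoxyphenyl)-1,3,8-trimethoxy-5-(4-methoxybenzyl)-11-(4-methoxyphenyl)-10,11-dihydro-5H-dibenzo[a,d][7]annulene-5,6-diol (either configuration at C5)
Conditions: LaCl3·2LiCl, THF, 0 °C → rt; aq. NH4Cl
Reagents that add atoms: none
Why: 1,2-Addition of the benzylic Grignard reagent to the diaryl ketone brings in Cc with ring H; the first equivalent deprotonates the phenol and LaCl3·2LiCl raises the electrophilicity of the hindered carbonyl. The carbinol configuration does not matter because this carbon becomes planar in step 17.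

Step 17
Reactants: 25 (10R,11S)-10-(5-bromo-2-methoxyphenyl)-1,3,8-trimethoxy-5-(4-methoxybenzyl)-11-(4-methoxyphenyl)-10,11-dihydro-5H-dibenzo[a,d][7]annulene-5,6-diol
Product: 27 (1S,6R,7S,11bS)-6-(5-bromo-2-methoxyphenyl)-4,8,10-trimethoxy-1,7-bis(4-methoxyphenyl)-1,6,7,11b-tetrahydrobenzo[6,7]cyclohepta[1,2,3-cd][1]benzofuran, via benzylidene phenol 26 (not isolated)
Conditions: TsOH·H2O (0.1 equiv), toluene, 60 °C
Reagents that add atoms: none
Why: Acid ionises the tertiary ortho-hydroxy benzhydrylic alcohol and proton loss gives the 2-hydroxystilbene-type alkene 26; protonation at Cb and attack of the phenol oxygen on the 4-methoxybenzylic cation at Cc then close the dihydrofuran (acid-catalysed hydroalkoxylation). The O–Cc bond re-ionises and Cb is reprotonated via 26, so both centres should settle thermodynamically: rings F and H trans on the five-membered ring (Cc S), and Cb (S) with H–Cb and H–Ca together on the face of ring E opposite the Cd–ring F bridge. The Cb epimer would force ring D against H–Cb.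

Step 18
Reactants: 27 (1S,6R,7S,11bS)-6-(5-bromo-2-methoxyphenyl)-4,8,10-trimethoxy-1,7-bis(4-methoxyphenyl)-1,6,7,11b-tetrahydrobenzo[6,7]cyclohepta[1,2,3-cd][1]benzofuran
Product: 28 4-methoxy-3-[(1S,6R,7S,11bS)-4,8,10-trimethoxy-1,7-bis(4-methoxyphenyl)-1,6,7,11b-tetrahydrobenzo[6,7]cyclohepta[1,2,3-cd][1]benzofuran-6-yl]benzaldehyde
Conditions: n-BuLi, THF, −78 °C; DMF, −78 → 0 °C; aq. NH4Cl
Reagents that add atoms: N,N-dimethylformamide, CN(C)C=O
Why: Bromine–lithium exchange at −78 °C is faster than deprotonation of any benzylic C–H bond, and the aryllithium is formylated by DMF (Bouveault-type formylation).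

Step 19
Reactants: 10 diethyl {[3-(3,5-dimethoxyphenyl)-6-methoxy-2-(4-methoxyphenyl)benzofuran-4-yl]methyl}phosphonate; 28 4-methoxy-3-[(1S,6R,7S,11bS)-4,8,10-trimethoxy-1,7-bis(4-methoxyphenyl)-1,6,7,11b-tetrahydrobenzo[6,7]cyclohepta[1,2,3-cd][1]benzofuran-6-yl]benzaldehyde
Product: 29 3-(3,5-dimethoxyphenyl)-6-methoxy-2-(4-methoxyphenyl)-4-[(E)-2-{4-methoxy-3-[(1S,6R,7S,11bS)-4,8,10-trimethoxy-1,7-bis(4-methoxyphenyl)-1,6,7,11b-tetrahydrobenzo[6,7]cyclohepta[1,2,3-cd][1]benzofuran-6-yl]phenyl}ethenyl]benzofuran
Conditions: NaH, THF, 0 °C → rt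
Reagents that add atoms: none
Why: Horner–Wadsworth–Emmons olefination of the benzylic phosphonate carbanion with the unhindered aryl aldehyde should give the E-stilbene; no stereocentre carries an acidic hydrogen under these conditions.

Step 20
Reactants: 29 3-(3,5-dimethoxyphenyl)-6-methoxy-2-(4-methoxyphenyl)-4-[(E)-2-{4-methoxy-3-[(1S,6R,7S,11bS)-4,8,10-trimethoxy-1,7-bis(4-methoxyphenyl)-1,6,7,11b-tetrahydrobenzo[6,7]cyclohepta[1,2,3-cd][1]benzofuran-6-yl]phenyl}ethenyl]benzofuran
Product: 30 CNP0339094.1, 5-[6-hydroxy-2-(4-hydroxyphenyl)-4-[(E)-2-{4-hydroxy-3-[(1S,6R,7S,11bS)-4,8,10-trihydroxy-1,7-bis(4-hydroxyphenyl)-1,6,7,11b-tetrahydrobenzo[6,7]cyclohepta[1,2,3-cd][1]benzofuran-6-yl]phenyl}ethenyl]benzofuran-3-yl]benzene-1,3-diol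
Conditions: BBr3 (excess), CH2Cl2, −78 °C → rt; then MeOH/H2O
Reagents that add atoms: none
Why: BBr3 cleaves all ten aryl methyl ethers by Lewis acid–base complexation and bromide attack at methyl. Low temperature and short exposure are meant to keep the O–Cc bond and the stilbene intact; no stereocentre is touched.

## Compound list

1 | 3,5-dimethoxybenzyl alcohol | COc1cc(CO)cc(OC)c1 | starting material
2 | [(3,5-dimethoxybenzyl)oxy]triisopropylsilane | COc1cc(CO[Si](C(C)C)(C(C)C)C(C)C)cc(OC)c1 | intermediate
3 | 3,5-dimethoxybenzoyl chloride | COc1cc(cc(OC)c1)C(Cl)=O | starting material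
4 | (3,5-dimethoxyphenyl)[2,4-dimethoxy-6-(triisopropylsilyloxymethyl)phenyl]methanone | COc1cc(CO[Si](C(C)C)(C(C)C)C(C)C)c(C(=O)c2cc(OC)cc(OC)c2)c(OC)c1 | intermediate
5 | (3,5-dimethoxyphenyl)[2-hydroxy-4-methoxy-6-(triisopropylsilyloxymethyl)phenyl]methanone | COc1cc(CO[Si](C(C)C)(C(C)C)C(C)C)c(C(=O)c2cc(OC)cc(OC)c2)c(O)c1 | intermediate
6 | 4-methoxybenzoyl chloride | COc1ccc(cc1)C(Cl)=O | starting material
7 | 2-(3,5-dimethoxybenzoyl)-5-methoxy-3-(triisopropylsilyloxymethyl)phenyl 4-methoxybenzoate | COc1cc(CO[Si](C(C)C)(C(C)C)C(C)C)c(C(=O)c2cc(OC)cc(OC)c2)c(OC(=O)c2ccc(OC)cc2)c1 | intermediate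
8 | 3-(3,5-dimethoxyphenyl)-6-methoxy-2-(4-methoxyphenyl)-4-(triisopropylsilyloxymethyl)benzofuran | COc1cc(CO[Si](C(C)C)(C(C)C)C(C)C)c2c(c1)oc(-c1ccc(OC)cc1)c2-c1cc(OC)cc(OC)c1 | intermediate
9 | [3-(3,5-dimethoxyphenyl)-6-methoxy-2-(4-methoxyphenyl)benzofuran-4-yl]methanol | COc1cc(CO)c2c(c1)oc(-c1ccc(OC)cc1)c2-c1cc(OC)cc(OC)c1 | intermediate
10 | diethyl {[3-(3,5-dimethoxyphenyl)-6-methoxy-2-(4-methoxyphenyl)benzofuran-4-yl]methyl}phosphonate | CCOP(=O)(OCC)Cc1cc(OC)cc2oc(-c3ccc(OC)cc3)c(-c3cc(OC)cc(OC)c3)c12 | intermediate
11 | 5-bromo-2-hydroxybenzonitrile | N#Cc1cc(Br)ccc1O | starting material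
12 | 4-methoxybenzyl chloride | COc1ccc(CCl)cc1 | starting material
13 | 5-bromo-2-[(4-methoxybenzyl)oxy]benzonitrile | N#Cc1cc(Br)ccc1OCc1ccc(OC)cc1 | intermediate
14 | 3,5-dimethoxyphenylmagnesium chloride | COc1cc([Mg]Cl)cc(OC)c1 | starting material
15 | {5-bromo-2-[(4-methoxybenzyl)oxy]phenyl}(3,5-dimethoxyphenyl)methanimine (N-magnesium salt in the flask) | N=C(c1cc(OC)cc(OC)c1)c1cc(Br)ccc1OCc1ccc(OC)cc1 | intermediate (not isolated)
16 | {5-bromo-2-[(4-methoxybenzyl)oxy]phenyl}(3,5-dimethoxyphenyl)methanone | O=C(c1cc(OC)cc(OC)c1)c1cc(Br)ccc1OCc1ccc(OC)cc1 | intermediate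
17 | [{5-bromo-2-[(4-methoxybenzyl)oxy]phenyl}(3,5-dimethoxyphenyl)methylidene]hydrazine (either C=N geometry) | NN=C(c1cc(OC)cc(OC)c1)c1cc(Br)ccc1OCc1ccc(OC)cc1 | intermediate
18 | 4-bromo-2-[diazo(3,5-dimethoxyphenyl)methyl]-1-[(4-methoxybenzyl)oxy]benzene | [N-]=[N+]=C(c1cc(OC)cc(OC)c1)c1cc(Br)ccc1OCc1ccc(OC)cc1 | intermediate (not isolated)
19 | (2S,3R)-5-bromo-3-(3,5-dimethoxyphenyl)-2-(4-methoxyphenyl)-2,3-dihydrobenzofuran (2,3-cis; C3 = Ca, C2 = Cd) | Brc1ccc2O[C@H](c3ccc(OC)cc3)[C@H](c4cc(OC)cc(OC)c4)c2c1 | intermediate
20 | {2-[(2S,3R)-5-bromo-2-(4-methoxyphenyl)-2,3-dihydrobenzofuran-3-yl]-4,6-dimethoxyphenyl}(3,5-dimethoxyphenyl)methanone | Brc1ccc2O[C@H](c3ccc(OC)cc3)[C@H](c4cc(OC)cc(OC)c4C(=O)c4cc(OC)cc(OC)c4)c2c1 | intermediate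
21 | (10R,11S)-10-(5-bromo-2-hydroxyphenyl)-1,3,6,8-tetramethoxy-11-(4-methoxyphenyl)-10,11-dihydro-5H-dibenzo[a,d][7]annulen-5-one (C10 = Ca, C11 = Cd, aryl groups trans) | Oc1ccc(Br)cc1[C@H]2c3cc(OC)cc(OC)c3C(=O)c3cc(OC)cc(OC)c3[C@@H]2c2ccc(OC)cc2 | intermediate
22 | (10R,11S)-10-(5-bromo-2-methoxyphenyl)-1,3,6,8-tetramethoxy-11-(4-methoxyphenyl)-10,11-dihydro-5H-dibenzo[a,d][7]annulen-5-one | COc1ccc(Br)cc1[C@H]2c3cc(OC)cc(OC)c3C(=O)c3cc(OC)cc(OC)c3[C@@H]2c2ccc(OC)cc2 | intermediate
23 | (10R,11S)-10-(5-bromo-2-methoxyphenyl)-6-hydroxy-1,3,8-trimethoxy-11-(4-methoxyphenyl)-10,11-dihydro-5H-dibenzo[a,d][7]annulen-5-one | COc1ccc(Br)cc1[C@H]2c3cc(OC)cc(O)c3C(=O)c3cc(OC)cc(OC)c3[C@@H]2c2ccc(OC)cc2 | intermediate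
24 | 4-methoxybenzylmagnesium chloride | COc1ccc(C[Mg]Cl)cc1 | starting material
25 | (10R,11S)-10-(5-bromo-2-methoxyphenyl)-1,3,8-trimethoxy-5-(4-methoxybenzyl)-11-(4-methoxyphenyl)-10,11-dihydro-5H-dibenzo[a,d][7]annulene-5,6-diol (either configuration at C5) | COc1ccc(Br)cc1[C@H]2c3cc(OC)cc(O)c3C(O)(Cc3ccc(OC)cc3)c3cc(OC)cc(OC)c3[C@@H]2c2ccc(OC)cc2 | intermediate
26 | (10R,11S)-10-(5-bromo-2-methoxyphenyl)-1,3,8-trimethoxy-5-(4-methoxybenzylidene)-11-(4-methoxyphenyl)-10,11-dihydro-5H-dibenzo[a,d][7]annulen-6-ol (either alkene geometry) | COc1ccc(Br)cc1[C@H]2c3cc(OC)cc(O)c3C(=Cc3ccc(OC)cc3)c3cc(OC)cc(OC)c3[C@@H]2c2ccc(OC)cc2 | intermediate (not isolated)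
27 | (1S,6R,7S,11bS)-6-(5-bromo-2-methoxyphenyl)-4,8,10-trimethoxy-1,7-bis(4-methoxyphenyl)-1,6,7,11b-tetrahydrobenzo[6,7]cyclohepta[1,2,3-cd][1]benzofuran (C1 = Cc, C6 = Ca, C7 = Cd, C11b = Cb) | COc1ccc(Br)cc1[C@H]2c3cc(OC)cc4c3[C@H](c3cc(OC)cc(OC)c3[C@@H]2c2ccc(OC)cc2)[C@@H](c2ccc(OC)cc2)O4 | intermediate
28 | 4-methoxy-3-[(1S,6R,7S,11bS)-4,8,10-trimethoxy-1,7-bis(4-methoxyphenyl)-1,6,7,11b-tetrahydrobenzo[6,7]cyclohepta[1,2,3-cd][1]benzofuran-6-yl]benzaldehyde | COc1ccc(C=O)cc1[C@H]2c3cc(OC)cc4c3[C@H](c3cc(OC)cc(OC)c3[C@@H]2c2ccc(OC)cc2)[C@@H](c2ccc(OC)cc2)O4 | intermediate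
29 | deca-O-methyl ether of the target (E-stilbene; Ca R, Cd S, Cb S, Cc S) | COc1ccc(-c2oc3cc(OC)cc(/C=C/c4ccc(OC)c([C@H]5c6cc(OC)cc7c6[C@H](c6cc(OC)cc(OC)c6[C@@H]5c5ccc(OC)cc5)[C@@H](c5ccc(OC)cc5)O7)c4)c3c2-c2cc(OC)cc(OC)c2)cc1 | intermediate
30 | CNP0339094.1 (E-stilbene; Ca R, Cd S, Cb S, Cc S) | Oc1ccc(-c2oc3cc(O)cc(/C=C/c4ccc(O)c([C@H]5c6cc(O)cc7c6[C@H](c6cc(O)cc(O)c6[C@@H]5c5ccc(O)cc5)[C@@H](c5ccc(O)cc5)O7)c4)c3c2-c2cc(O)cc(O)c2)cc1 | target

## Step count and least certain steps

Total: 20 steps. Longest linear sequence: 13 steps (steps 8 to 20, from 11 and 12). The benzofuran branch is steps 1 to 7.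

Step 5 (key step). Most likely to go wrong: pinacol-type dimerisation of the ketone, or reduction that stops at the alcohol before the ester is attacked, because the ketone is di-ortho-substituted and the C3/C4 region is crowded. Fallback, from 5 back to 8: alkylation of 5 with 12 (K2CO3, DMF) should give the 4-methoxybenzyl ether F1. With the phosphazene base P4-t-Bu in toluene at 100 °C the ether CH2 is deprotonated, the carbanion adds to the ketone and water is lost, which gives 8. The same C2–C3 bond is then made by carbanion addition instead of reductive coupling.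

Step 13. Most likely to go wrong: ring closure onto a ring that bears the carbonyl group is slow, so proton loss next to the cation (erosion of the configuration at Ca) or simple re-closure by the ring D oxygen may win. Fallback, from 19 back to 22, closing the seven-membered ring by acylation at Cb instead of alkylation at Cd:
- 19 is opened with BF3·OEt2 in CH2Cl2 at −40 °C in the presence of excess 2, which should be alkylated next to its side chain and anti to ring D to give the tetraarylethane phenol F4.
- MeI/K2CO3 gives the methyl ether F5, and n-Bu4NF the benzylic alcohol F6.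
- Dess–Martin periodinane gives the aldehyde F7, and NaClO2/NaH2PO4/2-methyl-2-butene the carboxylic acid F8.
- (CF3CO)2O in CH2Cl2 closes the ring by Friedel–Crafts acylation onto either equivalent ortho position of ring E and gives 22.

Step 12. Most likely to go wrong: ionisation of the benzylic C–O bond by the strong Lewis acid during acylation, or acylation between the two methoxy groups of ring E (poor regioselectivity next to the bulky benzylic carbon). Fallback, from 19 back to 20, without a strong Lewis acid: Vilsmeier–Haack formylation (POCl3, DMF) should give the aldehyde F2; addition of 14 gives the diaryl carbinol F3; Dess–Martin oxidation gives 20.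

Step 17. Most likely to go wrong: incomplete equilibration, so that protonation of 26 from the wrong face leaves the Cb epimer, or acid-induced reversal of the Cd–ring F bond on long heating. Fallback, from 23 back to 27, with Cb set by a catalyst:
- Alkylation of 23 with 12 (K2CO3, DMF) gives the 4-methoxybenzyl ether F9, and hydrazine the hydrazone F10.
- MnO2 gives the diazo compound F11.
- The enantiomer of Rh2(PTAD)4 that delivers hydrogen to Cb on the face of H–Ca inserts the carbene into the ether CH2 and gives the cis-dihydrofuran F12.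
- A catalytic amount of CF3CO2H in CH2Cl2 epimerises Cc through the benzylic cation and gives the trans compound 27.

Step 20. Most likely to go wrong: ionisation of the O–Cc bond by the Lewis acid, or protonation of the stilbene by HBr followed by Friedel–Crafts cyclisation onto ring C. Fallback, from 29 to 30, by a different mechanism: nucleophilic dealkylation with excess NaSEt in DMF at 130 °C, in which the thiolate attacks each methyl group (SN2) and the phenoxides are released under basic, non-ionising conditions. It makes no new compound (none, F0).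

Further compounds
F1 | step 5 | (3,5-dimethoxyphenyl){4-methoxy-2-[(4-methoxybenzyl)oxy]-6-(triisopropylsilyloxymethyl)phenyl}methanone | COc1cc(CO[Si](C(C)C)(C(C)C)C(C)C)c(C(=O)c2cc(OC)cc(OC)c2)c(OCc2ccc(OC)cc2)c1
F2 | step 12 | 2-[(2S,3R)-5-bromo-2-(4-methoxyphenyl)-2,3-dihydrobenzofuran-3-yl]-4,6-dimethoxybenzaldehyde | Brc1ccc2O[C@H](c3ccc(OC)cc3)[C@H](c4cc(OC)cc(OC)c4C=O)c2c1
F3 | step 12 | {2-[(2S,3R)-5-bromo-2-(4-methoxyphenyl)-2,3-dihydrobenzofuran-3-yl]-4,6-dimethoxyphenyl}(3,5-dimethoxyphenyl)methanol (either carbinol configuration) | Brc1ccc2O[C@H](c3ccc(OC)cc3)[C@H](c4cc(OC)cc(OC)c4C(O)c4cc(OC)cc(OC)c4)c2c1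
F4 | step 13 | 4-bromo-2-[(1R,2S)-1-(3,5-dimethoxyphenyl)-2-[2,4-dimethoxy-6-(triisopropylsilyloxymethyl)phenyl]-2-(4-methoxyphenyl)ethyl]phenol | Oc1ccc(Br)cc1[C@@H](c1cc(OC)cc(OC)c1)[C@H](c1c(CO[Si](C(C)C)(C(C)C)C(C)C)cc(OC)cc1OC)c1ccc(OC)cc1
F5 | step 13 | methyl ether of F4 | COc1ccc(Br)cc1[C@@H](c1cc(OC)cc(OC)c1)[C@H](c1c(CO[Si](C(C)C)(C(C)C)C(C)C)cc(OC)cc1OC)c1ccc(OC)cc1
F6 | step 13 | {2-[(1S,2R)-2-(5-bromo-2-methoxyphenyl)-2-(3,5-dimethoxyphenyl)-1-(4-methoxyphenyl)ethyl]-3,5-dimethoxyphenyl}methanol | COc1ccc(Br)cc1[C@@H](c1cc(OC)cc(OC)c1)[C@H](c1c(CO)cc(OC)cc1OC)c1ccc(OC)cc1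
F7 | step 13 | 2-[(1S,2R)-2-(5-bromo-2-methoxyphenyl)-2-(3,5-dimethoxyphenyl)-1-(4-methoxyphenyl)ethyl]-3,5-dimethoxybenzaldehyde | COc1ccc(Br)cc1[C@@H](c1cc(OC)cc(OC)c1)[C@H](c1c(C=O)cc(OC)cc1OC)c1ccc(OC)cc1
F8 | step 13 | 2-[(1S,2R)-2-(5-bromo-2-methoxyphenyl)-2-(3,5-dimethoxyphenyl)-1-(4-methoxyphenyl)ethyl]-3,5-dimethoxybenzoic acid | COc1ccc(Br)cc1[C@@H](c1cc(OC)cc(OC)c1)[C@H](c1c(C(=O)O)cc(OC)cc1OC)c1ccc(OC)cc1
F9 | step 17 | (10R,11S)-10-(5-bromo-2-methoxyphenyl)-1,3,8-trimethoxy-6-[(4-methoxybenzyl)oxy]-11-(4-methoxyphenyl)-10,11-dihydro-5H-dibenzo[a,d][7]annulen-5-one | COc1ccc(Br)cc1[C@H]2c3cc(OC)cc(OCc4ccc(OC)cc4)c3C(=O)c3cc(OC)cc(OC)c3[C@@H]2c2ccc(OC)cc2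
F10 | step 17 | hydrazone of F9 | COc1ccc(Br)cc1[C@H]2c3cc(OC)cc(OCc4ccc(OC)cc4)c3C(=NN)c3cc(OC)cc(OC)c3[C@@H]2c2ccc(OC)cc2
F11 | step 17 | 5-diazo compound from F10 | COc1ccc(Br)cc1[C@H]2c3cc(OC)cc(OCc4ccc(OC)cc4)c3C(=[N+]=[N-])c3cc(OC)cc(OC)c3[C@@H]2c2ccc(OC)cc2
F12 | step 17 | (1R,6R,7S,11bS)-6-(5-bromo-2-methoxyphenyl)-4,8,10-trimethoxy-1,7-bis(4-methoxyphenyl)-1,6,7,11b-tetrahydrobenzo[6,7]cyclohepta[1,2,3-cd][1]benzofuran (Cc epimer of 27, cis-dihydrofuran) | COc1ccc(Br)cc1[C@H]2c3cc(OC)cc4c3[C@H](c3cc(OC)cc(OC)c3[C@@H]2c2ccc(OC)cc2)[C@H](c2ccc(OC)cc2)O4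
F0 | step 20 | none | none
A1 | alternative 1 | 4-chloro-2-[(1S,6R,7S,11bS)-4,8,10-trimethoxy-1,7-bis(4-methoxyphenyl)-1,6,7,11b-tetrahydrobenzo[6,7]cyclohepta[1,2,3-cd][1]benzofuran-6-yl]phenyl methanesulfonate | CS(=O)(=O)Oc1ccc(Cl)cc1[C@H]2c3cc(OC)cc4c3[C@H](c3cc(OC)cc(OC)c3[C@@H]2c2ccc(OC)cc2)[C@@H](c2ccc(OC)cc2)O4
A2 | alternative 1 | aryl-free tetracycle: 4-chloro-2-[(6R,11bS)-1,7-dihydroxy-4,8,10-trimethoxy-1,6,7,11b-tetrahydrobenzo[6,7]cyclohepta[1,2,3-cd][1]benzofuran-6-yl]phenyl methanesulfonate (either configuration at C1 and C7) | CS(=O)(=O)Oc1ccc(Cl)cc1[C@H]2c3cc(OC)cc4c3[C@H](c3cc(OC)cc(OC)c3C2O)C(O)O4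
A3 | alternative 1 | anisole | COc1ccccc1
A4 | alternative 2 | (10R,11S)-10-(5-bromo-2-methoxyphenyl)-1,3,6,8-tetramethoxy-11-(4-methoxyphenyl)-10,11-dihydro-5H-dibenzo[a,d][7]annulen-5-one (identical with 22) | COc1ccc(Br)cc1[C@H]2c3cc(OC)cc(OC)c3C(=O)c3cc(OC)cc(OC)c3[C@@H]2c2ccc(OC)cc2
A5 | alternative 2 | trans-2-(5-bromo-2-methoxyphenyl)-4,6-dimethoxy-3-(4-methoxyphenyl)indan-1-one | COc1ccc(Br)cc1[C@H]1C(=O)c2cc(OC)cc(OC)c2[C@@H]1c1ccc(OC)cc1
A6 | alternative 2 | 3,5-dimethoxy-2-(trimethylsilyl)phenyl trifluoromethanesulfonate | COc1cc(OC)c([Si](C)(C)C)c(OS(=O)(=O)C(F)(F)F)c1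
A7 | alternative 3 | 3-(3,5-dimethoxyphenyl)-6-ethoxy-2-(4-methoxyphenyl)benzofuran-4-ol | CCOc1cc(O)c2c(c1)oc(-c1ccc(OC)cc1)c2-c1cc(OC)cc(OC)c1
A8 | alternative 3 | 2-diazo-1-[4-(3,5-dimethoxyphenyl)-5-(4-methoxyphenyl)furan-2-yl]ethan-1-one | [N-]=[N+]=CC(=O)c1cc(-c2cc(OC)cc(OC)c2)c(-c2ccc(OC)cc2)o1
A9 | alternative 3 | ethoxyacetylene | CCOC#C
A10 | alternative 3 | [4-(3,5-dimethoxyphenyl)-5-(4-methoxyphenyl)furan-2-yl]ketene | O=C=Cc1cc(-c2cc(OC)cc(OC)c2)c(-c2ccc(OC)cc2)o1
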